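The numbers in the tables are simulated from invented constants; the scatter is artificial.

Start with the easy step and count reagent, since each substrate and each partner takes one reagent on its way forward. Here is what you asked, with the runs so far:

common to all: substrate 0.50 M

| run | partner | reagent | remark | time |
|---|---|---|---|---|
| birch | 0.50 M | 0.50 M | run made earlier |  |
| cedar | 0.50 M | 1.1 M | run made earlier |  |
| flask | 0.500 M | 0.750 M |  | 5.0 h |

- birch (time / h: target / %, open intermediate / %): 0.500: 17.5, 6.0; 1.00: 17.4, 5.7; 2.50: 17.3, 6.4; 6.00: 17.1, 5.9
- cedar (time / h: target / %, open intermediate / %): 1.50: 30.1, 69.9; 3.00: 30.1, 69.9; 5.00: 30.6, 69.8; 6.00: 29.8, 69.7

(standard deviation of a reading: 0.5 percentage points)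

- why nothing more happens at 5.0 h, or that something still does (the reagent has run out first / all of the substrate has reacted / it is still moving)
- the target standing at 5.0 h, as a percentage of the substrate charged
- the open intermediate standing at 5.0 h, as a percentage of the substrate charged

- what was read earlier has a scatter of 0.5 percentage points, one standard deviation
- steps thought possible: substrate + reagent -> open intermediate; reagent + partner -> second intermediate; open intermediate + second intermediate -> target; 2 second intermediate -> homo product; second intermediate -> side product; reagent -> decomposition product
- the reaction counts as stopped when no species that holds the substrate changes by six tenths of a point or more over the second half of the time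

Both earlier runs are flat within the scatter, so I read them as end points. At its first reading, birch has 0.118 M of substrate reacted out of 0.50 M of reagent, so in birch, with reagent decomposition set aside, partner takes more reagent than substrate. For this flask and cedar, both charged with more reagent than birch, I therefore freeze the partner's demand at its full charge.

My rule is the surplus W: reagent charged minus partner charged, divided by substrate charged. For this flask W is 50.0%. For cedar W is 120%, above the whole substrate charge, and its first target and open intermediate readings add to 100%. W in this flask is below the whole charge, so I call reagent the limiting reagent here and expect target plus open intermediate near W.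

Your forecast says 29% target and 22% open intermediate, and gives as the ending: the reagent has run out first, in its words “The reagent runs out again”. Its sum, 51.0%, stands slightly above my W.

The flask gives 29.0% target and 22.9% open intermediate, and the ending is: the reagent has run out first, with 0% of the reagent left. Partner left is 2.0% of its charge, so the frozen demand was slightly too high. Handing that unused partner's reagent back to W gives 52.0%, and the two answers add to 51.9%.

    substrate + reagent → open intermediate (k = 0.00670 M⁻¹ s⁻¹)
    reagent + partner → second intermediate (k = 0.0360 M⁻¹ s⁻¹)
    open intermediate + second intermediate → target (k = 0.0920 M⁻¹ s⁻¹)
    2 second intermediate → homo product (k = 0.0860 M⁻¹ s⁻¹)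
    second intermediate → side product (k = 0.00140 s⁻¹)
    reagent → decomposition product (k = 9.90 × 10⁻⁷ s⁻¹)

For the neighbour with 0.20 M of partner, W is 110%, above the whole substrate charge, so I expect the substrate charge to be covered and 6.67% of the charged reagent to remain. That neighbour computes to 0.024% substrate left and 6.5% reagent left, with 19.2% target and 80.8% open intermediate.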